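The isoflavan is cut around C3, which carries ring B directly (C3–C1′) and ring A through the C4 methylene (C4–C4a); C3–C4 is therefore introduced as a vinyl unit. A single palladium-catalysed conjunctive cross-coupling unites vinylboronic pinacol ester, the ring B aryllithium and the ring A aryl bromide, forms both bonds and leaves C3 as an enantioenriched secondary boronic ester. Its precursors are a ring B bromide with two methoxymethyl ethers and the 2-methylbut-3-en-2-yl group, and a ring A bromide with two silyl ethers and the silylated tertiary alcohol. The C3–B bond then takes up C2 with retention; oxidation, desilylation, Mitsunobu closure of ring C and acetal cleavage finish the synthesis.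

Key step: step 10

Assumption 1: monoalkylation of 4-bromoresorcinol is taken to occur mainly at the hydroxyl para to bromine (the less hindered one); the regiochemistry of 3 is to be confirmed by NOE and minor isomers removed by chromatography.
Assumption 2: the (Sp,Sp) antipode of MandyPhos is taken, by analogy with simpler aryl partners, to lead to the (R)-boronic ester; if the sense proves opposite, the (Rp,Rp) antipode is used.
Assumption 3: 2-iodoresorcinol is a catalogue compound; it is otherwise one step from resorcinol (I2, NaHCO3, water).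

**Ring B bromide**

Step 1
Reactants: 1 4-bromoresorcinol; 2 1-bromo-3-methylbut-2-ene
Product: 3 2-bromo-5-[(3-methylbut-2-en-1-yl)oxy]phenol
Conditions: K2CO3 (1.1 equiv), acetone, rt
Reagents that add atoms: none
Why: Williamson ether synthesis with one equivalent of the allylic bromide should take place mainly at the hydroxyl para to bromine, and the mono-ether is separable from bis-ether and regioisomer.

Step 2
Reactants: 3 2-bromo-5-[(3-methylbut-2-en-1-yl)oxy]phenol
Product: 4 1-bromo-2-(methoxymethoxy)-4-[(3-methylbut-2-en-1-yl)oxy]benzene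
Conditions: NaH, MOMCl, DMF, 0 °C to rt
Reagents that add atoms: chloromethyl methyl ether (MOMCl), COCCl
Why: O-alkylation of the phenoxide with MOMCl is routine, and the acetal placed here later shields C3′ in the rearrangement and chelates lithium in step 10.

Step 3
Reactants: 4 1-bromo-2-(methoxymethoxy)-4-[(3-methylbut-2-en-1-yl)oxy]benzene
Product: 5 4-bromo-5-(methoxymethoxy)-2-(2-methylbut-3-en-2-yl)phenol
Conditions: EtOH/H2O (4:1), 130 °C, sealed vessel
Reagents that add atoms: none
Why: The aromatic Claisen rearrangement ([3,3]-sigmatropic) of an aryl prenyl ether should deliver the 1,1-dimethylallyl group to the open ortho position C5′ and not to C3′ between the two oxygens, and aqueous ethanol at moderate temperature should limit loss of isoprene and further rearrangement.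

Step 4
Reactants: 5 4-bromo-5-(methoxymethoxy)-2-(2-methylbut-3-en-2-yl)phenol
Product: 6 1-bromo-2,4-bis(methoxymethoxy)-5-(2-methylbut-3-en-2-yl)benzene
Conditions: NaH, MOMCl, DMF, 0 °C to rt
Reagents that add atoms: chloromethyl methyl ether (MOMCl), COCCl
Why: Alkylation of the sodium phenoxide in DMF is the standard way to acetalise a phenol flanked by a tertiary alkyl group.

**Ring A bromide**

Step 5
Reactants: 7 2-iodoresorcinol
Product: 8 2-iodo-1,3-bis(tert-butyldimethylsilyloxy)benzene
Conditions: TBSCl, imidazole, DMF, rt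
Reagents that add atoms: tert-butyldimethylsilyl chloride (TBSCl), CC(C)(C)[Si](C)(C)Cl
Why: Imidazole-promoted silylation of phenols is routine and gives ethers that are orthogonal to the acetals of ring B.

Step 6
Reactants: 8 2-iodo-1,3-bis(tert-butyldimethylsilyloxy)benzene; 9 2-methylbut-3-yn-2-ol
Product: 10 4-[2,6-bis(tert-butyldimethylsilyloxy)phenyl]-2-methylbut-3-yn-2-ol
Conditions: PdCl2(PPh3)2 (cat.), CuI (cat.), Et3N, THF, 60 °C
Reagents that add atoms: none
Why: Sonogashira coupling of an aryl iodide with a terminal alkyne tolerates the two flanking silyloxy groups because the alkynyl partner is slim, and the silyl ethers prevent cyclisation to a benzofuran.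

Step 7
Reactants: 10 4-[2,6-bis(tert-butyldimethylsilyloxy)phenyl]-2-methylbut-3-yn-2-ol
Product: 11 4-[2,6-bis(tert-butyldimethylsilyloxy)phenyl]-2-methylbutan-2-ol
Conditions: H2 (1 atm), Pd/C, EtOAc, rt
Reagents that add atoms: none
Why: Heterogeneous catalytic hydrogenation saturates the alkyne to the two-carbon bridge under neutral conditions, with no halogen or other alkene yet present.

Step 8
Reactants: 11 4-[2,6-bis(tert-butyldimethylsilyloxy)phenyl]-2-methylbutan-2-ol
Product: 12 4-[3-bromo-2,6-bis(tert-butyldimethylsilyloxy)phenyl]-2-methylbutan-2-ol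
Conditions: NBS (1.0 equiv), MeCN, 0 °C
Reagents that add atoms: N-bromosuccinimide (NBS), O=C1CCC(=O)N1Br
Why: Electrophilic aromatic bromination goes ortho to one silyloxy group and para to the other, the two such positions being equivalent by symmetry, while the position meta to both oxygens is not activated.

Step 9
Reactants: 12 4-[3-bromo-2,6-bis(tert-butyldimethylsilyloxy)phenyl]-2-methylbutan-2-ol
Product: 13 1-bromo-2,4-bis(tert-butyldimethylsilyloxy)-3-[3-methyl-3-(triethylsilyloxy)butyl]benzene
Conditions: TESOTf, 2,6-lutidine, CH2Cl2, 0 °C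
Reagents that add atoms: triethylsilyl trifluoromethanesulfonate (TESOTf), CC[Si](CC)(CC)OS(=O)(=O)C(F)(F)F
Why: Silylation of a tertiary alcohol with a silyl triflate and a hindered pyridine base is standard and leaves aryl silyl ethers and the aryl bromide untouched.

**Coupling and endgame**

Step 10
Reactants: 6 1-bromo-2,4-bis(methoxymethoxy)-5-(2-methylbut-3-en-2-yl)benzene; 14 vinylboronic acid pinacol ester; 13 1-bromo-2,4-bis(tert-butyldimethylsilyloxy)-3-[3-methyl-3-(triethylsilyloxy)butyl]benzene
Product: 17 2-[(1R)-1-[2,4-bis(methoxymethoxy)-5-(2-methylbut-3-en-2-yl)phenyl]-2-{2,4-bis(tert-butyldimethylsilyloxy)-3-[3-methyl-3-(triethylsilyloxy)butyl]phenyl}ethyl]-4,4,5,5-tetramethyl-1,3,2-dioxaborolane, via ring B aryllithium 15 (not isolated), via lithium aryl(vinyl)boronate complex 16 (not isolated)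
Conditions: 6, t-BuLi (2.0 equiv), Et2O, −78 °C; 14, −78 °C to rt; solvent changed to THF; 13, Pd(OAc)2 (3 mol%), (Sp,Sp)-MandyPhos [1,1′-bis(diphenylphosphino)-2,2′-bis(α-(dimethylamino)benzyl)ferrocene, C52H50FeN2P2] (3.6 mol%), NaOSO2CF3 (NaOTf, 3 equiv), 50 °C
Reagents that add atoms: none
Why: Bromine–lithium exchange gives 15, which adds to boron of 14 to form 16; zerovalent palladium inserts into the C–Br bond of 13, the cationic divalent arylpalladium species (bromide removed as NaBr) binds the vinyl group of 16, ring B shifts from boron to the internal carbon anti to palladium, and reductive elimination from the alkylpalladium joins the terminal carbon to ring A (C4–C4a). The closest known reaction type is the enantioselective conjunctive cross-coupling of aryl(vinyl)boronate complexes with aryl halides or triflates under Pd(OAc)2 and MandyPhos. No ring is closed. C3 is the only new stereocentre and is set by the chiral bisphosphine, which fixes the alkene face that palladium occupies during the 1,2-shift. The step needs the metalate shift to outrun direct Suzuki-type transfer, beta-hydride elimination and Heck reaction at the other alkene; the chelating ligand, the halide scavenger, the electron-rich and therefore mobile ring B, and the quaternary carbon that shields the 2-methylbut-3-en-2-yl alkene should secure this.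

Step 11
Reactants: 17 the (R)-secondary boronic ester from step 10
Product: 19 (2R)-2-[2,4-bis(methoxymethoxy)-5-(2-methylbut-3-en-2-yl)phenyl]-3-{2,4-bis(tert-butyldimethylsilyloxy)-3-[3-methyl-3-(triethylsilyloxy)butyl]phenyl}propan-1-ol, via homologated primary boronic ester 18 (not isolated)
Conditions: BrCH2Cl, n-BuLi, THF, −78 °C to rt; then NaBO3·4H2O, THF/H2O, rt
Reagents that add atoms: bromochloromethane, ClCBr; sodium perborate tetrahydrate (NaBO3·4H2O), [Na+].[Na+].O[B-]1(O)OO[B-](O)(O)OO1
Why: In the Matteson homologation, chloromethyllithium made in situ adds to boron and C3 migrates to the CH2 carbon with retention as chloride leaves, after which perborate oxidation of the primary C–B bond gives the alcohol without touching C3, the silyl ethers, the acetals or the alkene.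

Step 12
Reactants: 19 the (2R)-propan-1-ol from step 11
Product: 20 4-[(2R)-2-[2,4-bis(methoxymethoxy)-5-(2-methylbut-3-en-2-yl)phenyl]-3-hydroxypropyl]-2-(3-hydroxy-3-methylbutyl)benzene-1,3-diol
Conditions: Bu4NF (3.5 equiv), THF, 0 °C to rt
Reagents that add atoms: none
Why: Fluoride-induced desilylation should remove both aryl silyl ethers and the tertiary triethylsilyl ether in one operation, while the methoxymethyl acetals and C3 are unaffected.

Step 13
Reactants: 20 the ring A diol from step 12
Product: 21 (3R)-3-[2,4-bis(methoxymethoxy)-5-(2-methylbut-3-en-2-yl)phenyl]-8-(3-hydroxy-3-methylbutyl)-3,4-dihydro-2H-chromen-7-ol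
Conditions: PPh3, DIAD, THF (0.01 M), 0 °C to rt
Reagents that add atoms: none
Why: In this intramolecular Mitsunobu etherification the activated primary alcohol is displaced by the phenolic O1 in a 6-exo-tet closure that forms O1–C2; the tertiary alcohol is inert, O7 cannot reach C2 and the ring B oxygens are masked, so C3 is not involved.

Step 14
Reactants: 21 the bis(methoxymethyl) isoflavan from step 13
Product: 22 (3R)-3-[2,4-dihydroxy-5-(2-methylbut-3-en-2-yl)phenyl]-8-(3-hydroxy-3-methylbutyl)-3,4-dihydro-2H-chromen-7-ol (CNP0420388.1)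
Conditions: HCl (3 M aq), MeOH, rt to 35 °C
Reagents that add atoms: none
Why: Acid-catalysed acetal exchange with methanol cleaves both aryl methoxymethyl ethers under conditions mild enough that ionisation of the tertiary alcohol and protonation of the monosubstituted alkene should remain slow.

**Compound list**

1 | 4-bromoresorcinol | Oc1ccc(Br)c(O)c1 | starting material
2 | 1-bromo-3-methylbut-2-ene | CC(C)=CCBr | starting material
3 | 2-bromo-5-[(3-methylbut-2-en-1-yl)oxy]phenol | CC(C)=CCOc1ccc(Br)c(O)c1 | intermediate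
4 | 1-bromo-2-(methoxymethoxy)-4-[(3-methylbut-2-en-1-yl)oxy]benzene | CC(C)=CCOc1ccc(Br)c(OCOC)c1 | intermediate
5 | 4-bromo-5-(methoxymethoxy)-2-(2-methylbut-3-en-2-yl)phenol | C=CC(C)(C)c1cc(Br)c(OCOC)cc1O | intermediate
6 | 1-bromo-2,4-bis(methoxymethoxy)-5-(2-methylbut-3-en-2-yl)benzene (ring B bromide) | C=CC(C)(C)c1cc(Br)c(OCOC)cc1OCOC | intermediate
7 | 2-iodoresorcinol | Oc1cccc(O)c1I | starting material
8 | 2-iodo-1,3-bis(tert-butyldimethylsilyloxy)benzene | CC(C)(C)[Si](C)(C)Oc1cccc(O[Si](C)(C)C(C)(C)C)c1I | intermediate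
9 | 2-methylbut-3-yn-2-ol | CC(C)(O)C#C | starting material
10 | 4-[2,6-bis(tert-butyldimethylsilyloxy)phenyl]-2-methylbut-3-yn-2-ol | CC(C)(O)C#Cc1c(O[Si](C)(C)C(C)(C)C)cccc1O[Si](C)(C)C(C)(C)C | intermediate
11 | 4-[2,6-bis(tert-butyldimethylsilyloxy)phenyl]-2-methylbutan-2-ol | CC(C)(O)CCc1c(O[Si](C)(C)C(C)(C)C)cccc1O[Si](C)(C)C(C)(C)C | intermediate
12 | 4-[3-bromo-2,6-bis(tert-butyldimethylsilyloxy)phenyl]-2-methylbutan-2-ol | CC(C)(O)CCc1c(O[Si](C)(C)C(C)(C)C)ccc(Br)c1O[Si](C)(C)C(C)(C)C | intermediate
13 | 1-bromo-2,4-bis(tert-butyldimethylsilyloxy)-3-[3-methyl-3-(triethylsilyloxy)butyl]benzene (ring A bromide) | Brc1ccc(O[Si](C)(C)C(C)(C)C)c(CCC(C)(C)O[Si](CC)(CC)CC)c1O[Si](C)(C)C(C)(C)C | intermediate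
14 | vinylboronic acid pinacol ester | C=CB1OC(C)(C)C(C)(C)O1 | starting material
15 | [2,4-bis(methoxymethoxy)-5-(2-methylbut-3-en-2-yl)phenyl]lithium, formed in situ | [Li]c1cc(C(C)(C)C=C)c(OCOC)cc1OCOC | intermediate
16 | lithium [2,4-bis(methoxymethoxy)-5-(2-methylbut-3-en-2-yl)phenyl](ethenyl)(pinacolato)borate, formed in situ | [Li+].C=C[B-]1(c2cc(C(C)(C)C=C)c(OCOC)cc2OCOC)OC(C)(C)C(C)(C)O1 | intermediate
17 | 2-[(1R)-1-[2,4-bis(methoxymethoxy)-5-(2-methylbut-3-en-2-yl)phenyl]-2-{2,4-bis(tert-butyldimethylsilyloxy)-3-[3-methyl-3-(triethylsilyloxy)butyl]phenyl}ethyl]-4,4,5,5-tetramethyl-1,3,2-dioxaborolane | C=CC(C)(C)c1cc([C@@H](Cc2ccc(O[Si](C)(C)C(C)(C)C)c(CCC(C)(C)O[Si](CC)(CC)CC)c2O[Si](C)(C)C(C)(C)C)B2OC(C)(C)C(C)(C)O2)c(OCOC)cc1OCOC | intermediate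
18 | 2-[(2R)-2-[2,4-bis(methoxymethoxy)-5-(2-methylbut-3-en-2-yl)phenyl]-3-{2,4-bis(tert-butyldimethylsilyloxy)-3-[3-methyl-3-(triethylsilyloxy)butyl]phenyl}propyl]-4,4,5,5-tetramethyl-1,3,2-dioxaborolane, formed in situ | C=CC(C)(C)c1cc([C@@H](Cc2ccc(O[Si](C)(C)C(C)(C)C)c(CCC(C)(C)O[Si](CC)(CC)CC)c2O[Si](C)(C)C(C)(C)C)CB2OC(C)(C)C(C)(C)O2)c(OCOC)cc1OCOC | intermediate
19 | (2R)-2-[2,4-bis(methoxymethoxy)-5-(2-methylbut-3-en-2-yl)phenyl]-3-{2,4-bis(tert-butyldimethylsilyloxy)-3-[3-methyl-3-(triethylsilyloxy)butyl]phenyl}propan-1-ol | C=CC(C)(C)c1cc([C@@H](Cc2ccc(O[Si](C)(C)C(C)(C)C)c(CCC(C)(C)O[Si](CC)(CC)CC)c2O[Si](C)(C)C(C)(C)C)CO)c(OCOC)cc1OCOC | intermediate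
20 | 4-[(2R)-2-[2,4-bis(methoxymethoxy)-5-(2-methylbut-3-en-2-yl)phenyl]-3-hydroxypropyl]-2-(3-hydroxy-3-methylbutyl)benzene-1,3-diol | C=CC(C)(C)c1cc([C@@H](Cc2ccc(O)c(CCC(C)(C)O)c2O)CO)c(OCOC)cc1OCOC | intermediate
21 | (3R)-3-[2,4-bis(methoxymethoxy)-5-(2-methylbut-3-en-2-yl)phenyl]-8-(3-hydroxy-3-methylbutyl)-3,4-dihydro-2H-chromen-7-ol | C=CC(C)(C)c1cc([C@@H]2COc3c(ccc(O)c3CCC(C)(C)O)C2)c(OCOC)cc1OCOC | intermediate
22 | (3R)-3-[2,4-dihydroxy-5-(2-methylbut-3-en-2-yl)phenyl]-8-(3-hydroxy-3-methylbutyl)-3,4-dihydro-2H-chromen-7-ol | C=CC(C)(C)c1cc([C@@H]2COc3c(ccc(O)c3CCC(C)(C)O)C2)c(O)cc1O | target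

Total step count: 14. Longest linear sequence: 10 steps (7 to 22, steps 5 to 14); the ring B branch (steps 1 to 4) joins at step 10.

**Steps most likely to fail**

1. Step 10. Oxidative addition and alkene binding may be slowed by the ortho oxygen substituents on both aryl partners, so that direct Suzuki-type transfer from boron, protodeboronation of 16 or erosion of facial selectivity compete. The fallback sets out from 15 (made from 6 as in step 10) and from 13 and returns at 17; it sets C3 by a sparteine-mediated lithiation–borylation. Aryllithium 15 is quenched with 2-isopropoxy-4,4,5,5-tetramethyl-1,3,2-dioxaborolane to give the ring B arylboronic pinacol ester F1. Bromide 13 undergoes Stille coupling with Bu3SnCH=CH2 (Pd(PPh3)4, toluene, 100 °C) to the ring A styrene F2. Hydroboration with 9-BBN gives the B-(2-arylethyl)-9-borabicyclononane F3, which is oxidised in the same flask (NaBO3·4H2O) to the 2-arylethanol F4. N,N-Diisopropylcarbamoyl chloride and Et3N convert this into the carbamate F5. s-BuLi with (−)-sparteine (Et2O, −78 °C) removes the pro-S hydrogen next to oxygen to give the (S)-lithiated carbamate F6. F1 adds with retention to form the boronate complex F7, and on warming ring B shifts from boron to carbon with inversion as the carbamate leaves, which gives 17.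

2. Step 3. Migration to the crowded C3′ position, loss of isoprene or further rearrangement of the first-formed ortho-(1,1-dimethylallyl)phenol may spoil the regiochemical outcome. The fallback sets out from 1 and returns at 6; it builds the tertiary allyl group by enolate arylation instead of a sigmatropic shift. Double methoxymethylation of 1 (NaH, MOMCl, DMF) gives 1-bromo-2,4-bis(methoxymethoxy)benzene F8. Palladium-catalysed α-arylation of 2-methylpropanal (Pd(OAc)2, SPhos, Cs2CO3, dioxane, 90 °C) gives the α-quaternary aldehyde F9. Wittig methylenation (Ph3P=CH2, THF) gives 2,4-bis(methoxymethoxy)-1-(2-methylbut-3-en-2-yl)benzene F10. Bromination with NBS (MeCN, 0 °C) at C1′, para to the C4′ oxygen, then gives 6.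

3. Step 14. Acid may ionise the tertiary alcohol, which would then close onto O7 to a dimethylchroman ring, or add the C4′ hydroxyl across the terminal alkene before both acetals are gone. The fallback sets out from 21 and returns at 22; it cleaves the acetals by silyl transfer under buffered, non-protic conditions. TMSOTf with 2,2′-bipyridyl (MeCN, 0 °C to rt) converts both aryl acetals into aryl trimethylsilyl ethers and silylates the C7 hydroxyl and the tertiary alcohol, giving the tetrakis(trimethylsilyl) ether F11. Bu4NF (THF, 0 °C) then frees all four hydroxyls to give 22.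

Further compounds
F1 | step 10 | 2-[2,4-bis(methoxymethoxy)-5-(2-methylbut-3-en-2-yl)phenyl]-4,4,5,5-tetramethyl-1,3,2-dioxaborolane | C=CC(C)(C)c1cc(B2OC(C)(C)C(C)(C)O2)c(OCOC)cc1OCOC
F2 | step 10 | 1-ethenyl-2,4-bis(tert-butyldimethylsilyloxy)-3-[3-methyl-3-(triethylsilyloxy)butyl]benzene | C=Cc1ccc(O[Si](C)(C)C(C)(C)C)c(CCC(C)(C)O[Si](CC)(CC)CC)c1O[Si](C)(C)C(C)(C)C
F3 | step 10 | 9-(2-{2,4-bis(tert-butyldimethylsilyloxy)-3-[3-methyl-3-(triethylsilyloxy)butyl]phenyl}ethyl)-9-borabicyclo[3.3.1]nonane | C1CC2CCCC(C1)B2CCc1ccc(O[Si](C)(C)C(C)(C)C)c(CCC(C)(C)O[Si](CC)(CC)CC)c1O[Si](C)(C)C(C)(C)C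
F4 | step 10 | 2-{2,4-bis(tert-butyldimethylsilyloxy)-3-[3-methyl-3-(triethylsilyloxy)butyl]phenyl}ethanol | OCCc1ccc(O[Si](C)(C)C(C)(C)C)c(CCC(C)(C)O[Si](CC)(CC)CC)c1O[Si](C)(C)C(C)(C)C
F5 | step 10 | 2-{2,4-bis(tert-butyldimethylsilyloxy)-3-[3-methyl-3-(triethylsilyloxy)butyl]phenyl}ethyl N,N-diisopropylcarbamate | CC(C)N(C(C)C)C(=O)OCCc1ccc(O[Si](C)(C)C(C)(C)C)c(CCC(C)(C)O[Si](CC)(CC)CC)c1O[Si](C)(C)C(C)(C)C
F6 | step 10 | (1S)-1-lithio derivative of F5 (sparteine complex, lithium on the carbon bearing oxygen) | CC(C)N(C(C)C)C(=O)O[C@@H]([Li])Cc1ccc(O[Si](C)(C)C(C)(C)C)c(CCC(C)(C)O[Si](CC)(CC)CC)c1O[Si](C)(C)C(C)(C)C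
F7 | step 10 | lithium boronate complex of F6 with F1 (boron in place of lithium, retention) | [Li+].CC(C)N(C(C)C)C(=O)O[C@H](Cc1ccc(O[Si](C)(C)C(C)(C)C)c(CCC(C)(C)O[Si](CC)(CC)CC)c1O[Si](C)(C)C(C)(C)C)[B-]1(c2cc(C(C)(C)C=C)c(OCOC)cc2OCOC)OC(C)(C)C(C)(C)O1
F8 | step 3 | 1-bromo-2,4-bis(methoxymethoxy)benzene | COCOc1ccc(Br)c(OCOC)c1
F9 | step 3 | 2-[2,4-bis(methoxymethoxy)phenyl]-2-methylpropanal | COCOc1ccc(C(C)(C)C=O)c(OCOC)c1
F10 | step 3 | 2,4-bis(methoxymethoxy)-1-(2-methylbut-3-en-2-yl)benzene | C=CC(C)(C)c1ccc(OCOC)cc1OCOC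
F11 | step 14 | tetrakis(trimethylsilyl) ether of 22 (silyl on O7, O2′, O4′ and the tertiary oxygen) | C=CC(C)(C)c1cc([C@@H]2COc3c(ccc(O[Si](C)(C)C)c3CCC(C)(C)O[Si](C)(C)C)C2)c(O[Si](C)(C)C)cc1O[Si](C)(C)C
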